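The flavonol half is cut through ring C at O1–C2 and C3–C4. Its pyranone, carrying the aryl ether oxygen on C3, is the C4-oxidised form of a 3-aryloxy-2-arylbenzopyrylium ion. That cation assembles in one acid-mediated operation from a ring A salicylaldehyde (C4 as the formyl carbon, O1 as the phenol) and a ring B phenacyl aryl ether (C2 as the carbonyl, C3 as the methylene bearing the ether oxygen). The ether aryl group is 4-bromophenyl, which later becomes the C2 aryl of the (S)-flavanone by borylation and enantioselective rhodium-catalysed 1,4-addition to a chromone. Benzyl ethers mask all five phenols.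

Key step: step 3

Remark: 3 and 11 are treated as catalogue compounds; the facial sense in step 8 is assigned by analogy with additions of the same rhodium–diene catalyst to cyclic enones, and the enantiomeric diene would be taken if a model addition showed the opposite sense.

Step 1
Reactants: 1 2,4,6-trihydroxybenzaldehyde
Product: 2 2,4-bis(benzyloxy)-6-hydroxybenzaldehyde
Conditions: BnBr (2.05 equiv), K2CO3 (2.2 equiv), DMF, 0 °C to rt
Reagents that add atoms: benzyl bromide, BrCc1ccccc1
Why: Williamson etherification in which the para hydroxyl and then one ortho hydroxyl should react, while the remaining ortho hydroxyl is held back by its hydrogen bond to the formyl group.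

Step 2
Reactants: 3 2-bromo-1-[4-(benzyloxy)phenyl]ethanone; 4 4-bromophenol
Product: 5 1-[4-(benzyloxy)phenyl]-2-(4-bromophenoxy)ethanone
Conditions: K2CO3, acetone, reflux
Reagents that add atoms: none
Why: Williamson SN2 displacement of a phenacyl bromide by a phenoxide, which should give the unhindered aryloxymethyl ketone in one step from two commercial materials.

Step 3
Reactants: 2 2,4-bis(benzyloxy)-6-hydroxybenzaldehyde; 5 1-[4-(benzyloxy)phenyl]-2-(4-bromophenoxy)ethanone
Product: 7 5,7-bis(benzyloxy)-2-[4-(benzyloxy)phenyl]-3-(4-bromophenoxy)chromenylium chloride, via benzylidene ketone 6 (not isolated)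
Conditions: dry HCl (gas, to saturation), EtOAc, 0 °C, then 4 °C; salt collected by filtration
Reagents that add atoms: hydrogen chloride, Cl
Why: Acid enolises the only enolisable position, the OCH2 of 5, and the enol adds to the protonated formyl group of 2; loss of water gives benzylidene ketone 6 with the new C3–C4 bond. Acid equilibrates the alkene geometry, and in the E isomer the ring A phenol attacks the protonated ketone carbon in a 6-exo-trig closure (O1–C2) to a 2-hydroxy-2H-chromene, whose dehydration gives the aromatic benzopyrylium cation as the thermodynamic sink, expected to leave solution as its chloride. The closest known reaction type is the classical acid-mediated flavylium synthesis from salicylaldehydes and aryl alkoxymethyl ketones. No stereocentre is formed. The step needs only cross-selectivity and tolerance: 2 has no α-hydrogen and 5 has a single enolisable carbon, so one constitution results, and the benzyl aryl ethers and the aryl bromide should tolerate anhydrous HCl at 0 °C.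

Step 4
Reactants: 7 5,7-bis(benzyloxy)-2-[4-(benzyloxy)phenyl]-3-(4-bromophenoxy)chromenylium chloride
Product: 8 5,7-bis(benzyloxy)-2-[4-(benzyloxy)phenyl]-3-(4-bromophenoxy)-4H-chromene
Conditions: NaBH4, MeCN–THF, 0 °C (salt added to the hydride); product used promptly
Reagents that add atoms: none
Why: Hydride reduction of a 3-alkoxyflavylium salt to the flav-2-ene; addition should occur at the unsubstituted C4 because C2 is shielded by its aryl group and the neighbouring aryloxy group, and the product is the enol ether conjugated to ring B.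

Step 5
Reactants: 8 5,7-bis(benzyloxy)-2-[4-(benzyloxy)phenyl]-3-(4-bromophenoxy)-4H-chromene
Product: 9 5,7-bis(benzyloxy)-2-[4-(benzyloxy)phenyl]-3-(4-bromophenoxy)-4H-chromen-4-one
Conditions: pyridinium chlorochromate [C5H5NH][CrO3Cl] (2.5 equiv), Celite, CH2Cl2, rt to 40 °C
Reagents that add atoms: pyridinium chlorochromate, [O-][Cr](=O)(=O)Cl.c1cc[nH+]cc1
Why: Benzylic–allylic oxidation by hexavalent chromium, as in xanthene-to-xanthone and chromene-to-chromone oxidations; the C4 methylene between ring A and the C2=C3 enol ether is the most activated C–H position, and a chromate ester formed at C2 of the allyl system carries no hydrogen and can only revert or shift to C4, so oxidation should end at the C4 ketone.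

Step 6
Reactants: 9 5,7-bis(benzyloxy)-2-[4-(benzyloxy)phenyl]-3-(4-bromophenoxy)-4H-chromen-4-one
Product: 10 5,7-bis(benzyloxy)-2-[4-(benzyloxy)phenyl]-3-[4-(4,4,5,5-tetramethyl-1,3,2-dioxaborolan-2-yl)phenoxy]-4H-chromen-4-one
Conditions: bis(pinacolato)diboron, PdCl2(dppf) (3 mol%), KOAc, 1,4-dioxane, 90 °C
Reagents that add atoms: bis(pinacolato)diboron, CC1(C)OB(OC1(C)C)B1OC(C)(C)C(C)(C)O1
Why: Miyaura borylation; oxidative addition of zerovalent palladium into the aryl C–Br bond and acetate-assisted transmetalation with the diboron reagent should leave the flavone carbonyl and the ethers untouched.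

Step 7
Reactants: 11 1-[2,4-bis(benzyloxy)-6-hydroxyphenyl]ethanone
Product: 13 5,7-bis(benzyloxy)-4H-chromen-4-one, via enaminone 12 (not isolated)
Conditions: Me2NCH(OMe)2, toluene, 95 °C; then HCl (2 M aq., 1.5 equiv), CH2Cl2, 40 °C
Reagents that add atoms: N,N-dimethylformamide dimethyl acetal, COC(OC)N(C)C
Why: Enaminone formation at the acetyl methyl group, followed by acid-mediated conjugate addition of the phenol and loss of dimethylamine, is the standard closure of 2-hydroxyacetophenones to chromones unsubstituted at C2 and C3.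

Step 8
Reactants: 10 5,7-bis(benzyloxy)-2-[4-(benzyloxy)phenyl]-3-[4-(4,4,5,5-tetramethyl-1,3,2-dioxaborolan-2-yl)phenoxy]-4H-chromen-4-one; 13 5,7-bis(benzyloxy)-4H-chromen-4-one (1.5 equiv)
Product: 14 (2S)-5,7-bis(benzyloxy)-2-[4-({5,7-bis(benzyloxy)-2-[4-(benzyloxy)phenyl]-4-oxo-4H-chromen-3-yl}oxy)phenyl]-2,3-dihydro-4H-chromen-4-one
Conditions: [RhCl(C2H4)2]2 (2.5 mol%), (1S,4S)-2,5-diphenylbicyclo[2.2.2]octa-2,5-diene [(S,S)-Ph-bod, 5.5 mol%], K3PO4 (aq., 0.5 equiv), 1,4-dioxane, 50 °C
Reagents that add atoms: none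
Why: Rhodium-catalysed asymmetric 1,4-addition of an arylboron reagent to a chromone (Hayashi–Miyaura reaction): the aryl group of 10 should pass to a hydroxo-rhodium–diene complex and insert across C2=C3 of 13, the C2-symmetric diene directing it to the Re face of C2 to set 2S, after which water protonates the rhodium enolate; the fully substituted C2=C3 of the flavone in 10 is too hindered to compete as an acceptor.

Step 9
Reactants: 14 (2S)-5,7-bis(benzyloxy)-2-[4-({5,7-bis(benzyloxy)-2-[4-(benzyloxy)phenyl]-4-oxo-4H-chromen-3-yl}oxy)phenyl]-2,3-dihydro-4H-chromen-4-one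
Product: 15 (2S)-5,7-dihydroxy-2-(4-{[5,7-dihydroxy-2-(4-hydroxyphenyl)-4-oxo-4H-chromen-3-yl]oxy}phenyl)-2,3-dihydro-4H-chromen-4-one
Conditions: H2 (1 atm), 10% Pd/C, THF–MeOH, rt; stopped when five equivalents of H2 are taken up
Reagents that add atoms: none
Why: Catalytic hydrogenolysis of the five benzyl aryl ethers under neutral conditions should be faster than cleavage of the cyclic benzylic C2–O1 bond or reduction of the flavone alkene, and should leave the C2 stereocentre untouched.

Compound list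
1 | 2,4,6-trihydroxybenzaldehyde | O=Cc1c(O)cc(O)cc1O | starting material
2 | 2,4-bis(benzyloxy)-6-hydroxybenzaldehyde | O=Cc1c(O)cc(OCc2ccccc2)cc1OCc1ccccc1 | intermediate
3 | 2-bromo-1-[4-(benzyloxy)phenyl]ethanone | O=C(CBr)c1ccc(OCc2ccccc2)cc1 | starting material
4 | 4-bromophenol | Oc1ccc(Br)cc1 | starting material
5 | 1-[4-(benzyloxy)phenyl]-2-(4-bromophenoxy)ethanone | O=C(COc1ccc(Br)cc1)c1ccc(OCc2ccccc2)cc1 | intermediate
6 | (E)-3-[2,4-bis(benzyloxy)-6-hydroxyphenyl]-1-[4-(benzyloxy)phenyl]-2-(4-bromophenoxy)prop-2-en-1-one (ring A aryl cis to the aroyl group; geometry equilibrates in acid) | O=C(c1ccc(OCc2ccccc2)cc1)/C(Oc1ccc(Br)cc1)=C\c1c(O)cc(OCc2ccccc2)cc1OCc1ccccc1 | intermediate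
7 | 5,7-bis(benzyloxy)-2-[4-(benzyloxy)phenyl]-3-(4-bromophenoxy)chromenylium chloride | Brc1ccc(Oc2cc3c(OCc4ccccc4)cc(OCc4ccccc4)cc3[o+]c2-c2ccc(OCc3ccccc3)cc2)cc1.[Cl-] | intermediate
8 | 5,7-bis(benzyloxy)-2-[4-(benzyloxy)phenyl]-3-(4-bromophenoxy)-4H-chromene | Brc1ccc(OC2=C(c3ccc(OCc4ccccc4)cc3)Oc3cc(OCc4ccccc4)cc(OCc4ccccc4)c3C2)cc1 | intermediate
9 | 5,7-bis(benzyloxy)-2-[4-(benzyloxy)phenyl]-3-(4-bromophenoxy)-4H-chromen-4-one | O=c1c(Oc2ccc(Br)cc2)c(-c2ccc(OCc3ccccc3)cc2)oc2cc(OCc3ccccc3)cc(OCc3ccccc3)c12 | intermediate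
10 | 5,7-bis(benzyloxy)-2-[4-(benzyloxy)phenyl]-3-[4-(4,4,5,5-tetramethyl-1,3,2-dioxaborolan-2-yl)phenoxy]-4H-chromen-4-one | O=c1c(Oc2ccc(B3OC(C)(C)C(C)(C)O3)cc2)c(-c2ccc(OCc3ccccc3)cc2)oc2cc(OCc3ccccc3)cc(OCc3ccccc3)c12 | intermediate
11 | 1-[2,4-bis(benzyloxy)-6-hydroxyphenyl]ethanone | CC(=O)c1c(O)cc(OCc2ccccc2)cc1OCc1ccccc1 | starting material
12 | (E)-1-[2,4-bis(benzyloxy)-6-hydroxyphenyl]-3-(dimethylamino)prop-2-en-1-one | CN(C)/C=C/C(=O)c1c(O)cc(OCc2ccccc2)cc1OCc1ccccc1 | intermediate
13 | 5,7-bis(benzyloxy)-4H-chromen-4-one | O=c1ccoc2cc(OCc3ccccc3)cc(OCc3ccccc3)c12 | intermediate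
14 | (2S)-5,7-bis(benzyloxy)-2-[4-({5,7-bis(benzyloxy)-2-[4-(benzyloxy)phenyl]-4-oxo-4H-chromen-3-yl}oxy)phenyl]-2,3-dihydro-4H-chromen-4-one | O=C1C[C@@H](c2ccc(Oc3c(-c4ccc(OCc5ccccc5)cc4)oc4cc(OCc5ccccc5)cc(OCc5ccccc5)c4c3=O)cc2)Oc2cc(OCc3ccccc3)cc(OCc3ccccc3)c21 | intermediate
15 | (2S)-5,7-dihydroxy-2-(4-{[5,7-dihydroxy-2-(4-hydroxyphenyl)-4-oxo-4H-chromen-3-yl]oxy}phenyl)-2,3-dihydro-4H-chromen-4-one | O=C1C[C@@H](c2ccc(Oc3c(-c4ccc(O)cc4)oc4cc(O)cc(O)c4c3=O)cc2)Oc2cc(O)cc(O)c21 | target

Total step count: 9. Longest linear sequence: 7 steps (steps 1, 3, 4, 5, 6, 8, 9).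

Steps most likely to fail

Step 3. The acid may strip or shift benzyl groups on the electron-rich ring A, and the crossed aldol condensation may be slow enough for 2 and 5 to be consumed by side reactions before ring closure. The fallback sets out from 2 and 5 and returns at 7. The phenol of 2 would be capped (MeOCH2Cl, iPr2NEt, CH2Cl2) to give 2,4-bis(benzyloxy)-6-(methoxymethoxy)benzaldehyde F1. This would be condensed with 5 under Claisen–Schmidt conditions (KOH, EtOH–THF, rt) to the protected benzylidene ketone (Z)-3-[2,4-bis(benzyloxy)-6-(methoxymethoxy)phenyl]-1-[4-(benzyloxy)phenyl]-2-(4-bromophenoxy)prop-2-en-1-one F2. A short exposure to HCl in dioxane–MeOH at 0 °C should then remove the acetal, equilibrate the alkene and close ring C to salt 7. The slow bimolecular C–C bond formation is thereby moved out of the acid.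

Step 5. The chromium reagent may cleave the electron-rich C2=C3 enol ether, or hydride abstraction may stop at the benzopyrylium stage without oxygen transfer; hydride addition at C2 instead of C4 in step 4 would add to the loss. The fallback sets out from 2 and 5 and returns at 9, bringing C4 in at the ketone oxidation level and bypassing steps 3 to 5. The lithium enolate of 5 (LiN(SiMe3)2, THF, −78 °C) would add to 2,4-bis(benzyloxy)-6-(methoxymethoxy)benzaldehyde F1, made from 2 as above. This should give the aldol 3-[2,4-bis(benzyloxy)-6-(methoxymethoxy)phenyl]-1-[4-(benzyloxy)phenyl]-2-(4-bromophenoxy)-3-hydroxypropan-1-one F3. Dess–Martin periodinane in CH2Cl2 would oxidise it to the diketone 1-[2,4-bis(benzyloxy)-6-(methoxymethoxy)phenyl]-3-[4-(benzyloxy)phenyl]-2-(4-bromophenoxy)propane-1,3-dione F4. HCl in MeOH–THF at 50 °C would then remove the acetal and cyclodehydrate the freed phenol onto the ring B carbonyl to give flavone 9.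

Step 8. Transmetalation of the bulky pinacol boronate may be slow, so that protodeboronation of 10 competes. The electron-rich 5,7-dialkoxychromone may also accept the aryl group sluggishly. Base-induced ring opening of the flavanone to the hydroxychalcone may erode enantiomeric purity. The fallback sets out from 9 and 11 and returns at 14, forming the flavanone by O1–C2 closure and separating enantiomers. Reductive carbonylation of 9 (Pd(OAc)2, di(1-adamantyl)-n-butylphosphine, TMEDA, CO/H2, toluene, 100 °C) would give 4-({5,7-bis(benzyloxy)-2-[4-(benzyloxy)phenyl]-4-oxo-4H-chromen-3-yl}oxy)benzaldehyde F5. Claisen–Schmidt condensation with 11 (KOH, EtOH–THF, rt) would give the chalcone (E)-1-[2,4-bis(benzyloxy)-6-hydroxyphenyl]-3-[4-({5,7-bis(benzyloxy)-2-[4-(benzyloxy)phenyl]-4-oxo-4H-chromen-3-yl}oxy)phenyl]prop-2-en-1-one F6. Oxa-Michael closure (NaOAc, EtOH, reflux) would give the racemic flavanone rac-5,7-bis(benzyloxy)-2-[4-({5,7-bis(benzyloxy)-2-[4-(benzyloxy)phenyl]-4-oxo-4H-chromen-3-yl}oxy)phenyl]-2,3-dihydro-4H-chromen-4-one F7. Preparative chromatography on a chiral polysaccharide phase would then deliver the 2S enantiomer 14.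

Further compounds
F1 | step 3 | 2,4-bis(benzyloxy)-6-(methoxymethoxy)benzaldehyde | O=Cc1c(OCOC)cc(OCc2ccccc2)cc1OCc1ccccc1
F2 | step 3 | (Z)-3-[2,4-bis(benzyloxy)-6-(methoxymethoxy)phenyl]-1-[4-(benzyloxy)phenyl]-2-(4-bromophenoxy)prop-2-en-1-one | O=C(c1ccc(OCc2ccccc2)cc1)/C(Oc1ccc(Br)cc1)=C/c1c(OCOC)cc(OCc2ccccc2)cc1OCc1ccccc1
F3 | step 5 | 3-[2,4-bis(benzyloxy)-6-(methoxymethoxy)phenyl]-1-[4-(benzyloxy)phenyl]-2-(4-bromophenoxy)-3-hydroxypropan-1-one (racemic mixture of diastereomers) | O=C(c1ccc(OCc2ccccc2)cc1)C(Oc1ccc(Br)cc1)C(O)c1c(OCOC)cc(OCc2ccccc2)cc1OCc1ccccc1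
F4 | step 5 | 1-[2,4-bis(benzyloxy)-6-(methoxymethoxy)phenyl]-3-[4-(benzyloxy)phenyl]-2-(4-bromophenoxy)propane-1,3-dione | O=C(c1ccc(OCc2ccccc2)cc1)C(Oc1ccc(Br)cc1)C(=O)c1c(OCOC)cc(OCc2ccccc2)cc1OCc1ccccc1
F5 | step 8 | 4-({5,7-bis(benzyloxy)-2-[4-(benzyloxy)phenyl]-4-oxo-4H-chromen-3-yl}oxy)benzaldehyde | O=Cc1ccc(Oc2c(-c3ccc(OCc4ccccc4)cc3)oc3cc(OCc4ccccc4)cc(OCc4ccccc4)c3c2=O)cc1
F6 | step 8 | (E)-1-[2,4-bis(benzyloxy)-6-hydroxyphenyl]-3-[4-({5,7-bis(benzyloxy)-2-[4-(benzyloxy)phenyl]-4-oxo-4H-chromen-3-yl}oxy)phenyl]prop-2-en-1-one | O=C(/C=C/c1ccc(Oc2c(-c3ccc(OCc4ccccc4)cc3)oc3cc(OCc4ccccc4)cc(OCc4ccccc4)c3c2=O)cc1)c1c(O)cc(OCc2ccccc2)cc1OCc1ccccc1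
F7 | step 8 | rac-5,7-bis(benzyloxy)-2-[4-({5,7-bis(benzyloxy)-2-[4-(benzyloxy)phenyl]-4-oxo-4H-chromen-3-yl}oxy)phenyl]-2,3-dihydro-4H-chromen-4-one | O=C1CC(c2ccc(Oc3c(-c4ccc(OCc5ccccc5)cc4)oc4cc(OCc5ccccc5)cc(OCc5ccccc5)c4c3=O)cc2)Oc2cc(OCc3ccccc3)cc(OCc3ccccc3)c21
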